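**Retrosynthetic overview**
1. The last C–C bond is a trans-selective enolate alkylation of butyrolactone 39 (fragment A, C22 skeleton) with benzylic bromide 22 (fragment B, C18 skeleton); global desilylation then gives the target.
2. Fragment A comes from copper-catalysed opening of cyclopropane-fused lactone 34 (made from (R)-epichlorohydrin and a malonate) by the aryl metal of dihydrobenzofuran bromide 29, followed by decarboxylation.
3. 29 and 22 both derive from one imide 14 and one aldehyde 6: a syn-aldol plus acid-mediated phenol closure gives the trans-dihydrobenzofuran, and an anti-aldol gives the open (1S,2S)-diol.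
4. 14 and 6 both come from 4-bromo-2-methoxyphenol 3 (allylation/Claisen/oxidative cleavage, or silylation/formylation), which is made from catechol.
5. Ring order: the aromatic rings are bought as catechol; the dihydrobenzofuran ring (step 20) and the butyrolactone ring (step 23) are built in separate branches and joined in step 24.

Assumption: TBS = tert-butyldimethylsilyl, TIPS = triisopropylsilyl; both enantiomers of 4-benzyl-1,3-oxazolidin-2-one are bought as recoverable auxiliaries. The target as drawn is (3R,4R) at the lactone, (1S,2S) at the open diol and (2S,3R) at the dihydrobenzofuran.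

**Step 1**
Reactants: 1 catechol
Product: 2 guaiacol (2-methoxyphenol)
Conditions: MeI (1.0 equiv), K2CO3 (1.0 equiv), acetone, reflux
Reagents that add atoms: iodomethane, CI
Why: Williamson mono-O-methylation; with one equivalent of MeI the mono-ether predominates and veratrole and catechol are removed by extraction and distillation.

**Step 2**
Reactants: 2 guaiacol
Product: 3 4-bromo-2-methoxyphenol
Conditions: NBS, MeCN, 0 °C to rt
Reagents that add atoms: N-bromosuccinimide, BrN1C(=O)CCC1=O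
Why: Electrophilic aromatic bromination goes para to the free hydroxyl, the stronger of the two donors.

**Step 3**
Reactants: 3 4-bromo-2-methoxyphenol
Product: 4 (4-bromo-2-methoxyphenoxy)triisopropylsilane
Conditions: TIPSCl, imidazole, DMF, rt
Reagents that add atoms: chlorotriisopropylsilane, CC(C)[Si](Cl)(C(C)C)C(C)C
Why: Silyl ether formation gives a base-stable phenol protection that survives organolithium chemistry.

**Step 4**
Reactants: 4 (4-bromo-2-methoxyphenoxy)triisopropylsilane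
Product: 6 3-methoxy-4-(TIPSO)benzaldehyde, via aryllithium 5 (not isolated)
Conditions: n-BuLi, THF, −78 °C; DMF; aq NH4Cl
Reagents that add atoms: N,N-dimethylformamide, CN(C)C=O; n-butyllithium, [Li]CCCC (lithium in 5 only)
Why: Bromine–lithium exchange followed by formylation of the aryllithium with DMF (Bouveault-type aldehyde synthesis).

**Step 5**
Reactants: 3 4-bromo-2-methoxyphenol; 7 allyl bromide
Product: 8 1-(allyloxy)-4-bromo-2-methoxybenzene
Conditions: K2CO3, acetone, reflux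
Reagents that add atoms: none
Why: Williamson O-allylation of the phenoxide.

**Step 6**
Reactants: 8 1-(allyloxy)-4-bromo-2-methoxybenzene
Product: 9 2-allyl-4-bromo-6-methoxyphenol
Conditions: N,N-diethylaniline, 200 °C
Reagents that add atoms: none
Why: Aromatic Claisen [3,3]-sigmatropic rearrangement delivers the allyl group to the only free ortho position and re-aromatises to the phenol.

**Step 7**
Reactants: 9 2-allyl-4-bromo-6-methoxyphenol
Product: 10 (2-allyl-4-bromo-6-methoxyphenoxy)(tert-butyl)dimethylsilane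
Conditions: TBSCl, imidazole, DMF, rt
Reagents that add atoms: tert-butyl(chloro)dimethylsilane, CC(C)(C)[Si](C)(C)Cl
Why: Silyl ether formation masks the hindered phenol for the enolate and organolithium steps.

**Step 8**
Reactants: 10 (2-allyl-4-bromo-6-methoxyphenoxy)(tert-butyl)dimethylsilane
Product: 11 2-[5-bromo-2-(TBSO)-3-methoxyphenyl]acetaldehyde
Conditions: OsO4 (2 mol%), NaIO4, 2,6-lutidine, dioxane/H2O 3:1, rt
Reagents that add atoms: sodium periodate, [Na+].[O-]I(=O)(=O)=O (oxygen, relayed by OsO4)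
Why: Lemieux–Johnson oxidative cleavage (dihydroxylation, then periodate glycol cleavage) of the terminal alkene without touching the arene.

**Step 9**
Reactants: 11 2-[5-bromo-2-(TBSO)-3-methoxyphenyl]acetaldehyde
Product: 12 2-[5-bromo-2-(TBSO)-3-methoxyphenyl]acetic acid
Conditions: NaClO2, NaH2PO4, 2-methylbut-2-ene, t-BuOH/H2O, rt
Reagents that add atoms: sodium chlorite, [Na+].[O-]Cl=O
Why: Pinnick oxidation under buffered conditions, with 2-methylbut-2-ene scavenging HOCl so the electron-rich ring is not chlorinated.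

**Step 10**
Reactants: 12 2-[5-bromo-2-(TBSO)-3-methoxyphenyl]acetic acid
Product: 14 (4S)-4-benzyl-3-{[5-bromo-2-(TBSO)-3-methoxyphenyl]acetyl}-1,3-oxazolidin-2-one, via mixed anhydride 13 (not isolated)
Conditions: PivCl, Et3N, THF, −20 °C; then LiCl, (S)-4-benzyl-1,3-oxazolidin-2-one, −20 °C to rt
Reagents that add atoms: (S)-4-benzyl-1,3-oxazolidin-2-one, O=C1N[C@@H](Cc2ccccc2)CO1; pivaloyl chloride, CC(C)(C)C(Cl)=O (atoms in 13 only)
Why: N-acylation of the Evans auxiliary through the mixed pivalic anhydride (LiCl-assisted) gives the enolisable chiral imide.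

**Step 11**
Reactants: 14 imide; 6 3-methoxy-4-(TIPSO)benzaldehyde
Product: 16 (4S)-4-benzyl-3-{(2R,3S)-2-[5-bromo-2-(TBSO)-3-methoxyphenyl]-3-hydroxy-3-[3-methoxy-4-(TIPSO)phenyl]propanoyl}-1,3-oxazolidin-2-one, via silyl ether 15 (not isolated)
Conditions: MgCl2 (20 mol%), Et3N, TMSCl, EtOAc, rt; then 1 M HCl, THF, 0 °C
Reagents that add atoms: chlorotrimethylsilane, C[Si](C)(C)Cl (atoms in 15 only)
Why: Evans MgCl2-catalysed direct anti-aldol: the chelated Z-magnesium enolate is attacked on the face away from the auxiliary benzyl group through a boat-like transition state and the aldolate is trapped by TMSCl, setting C2 (R) and C3 (S) anti.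

**Step 12**
Reactants: 16 anti-aldol adduct
Product: 17 (1S,2S)-2-[5-bromo-2-(TBSO)-3-methoxyphenyl]-1-[3-methoxy-4-(TIPSO)phenyl]propane-1,3-diol
Conditions: LiBH4, H2O (1 equiv), THF, 0 °C
Reagents that add atoms: none
Why: Reductive removal of the auxiliary (hydride attack at the exocyclic imide carbonyl) gives the primary alcohol without touching either stereocentre.

**Step 13**
Reactants: 17 (1S,2S)-diol
Product: 18 5-bromo-1-{(1S,2S)-1,3-bis(TBSO)-1-[3-methoxy-4-(TIPSO)phenyl]propan-2-yl}-2-(TBSO)-3-methoxybenzene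
Conditions: TBSOTf (3 equiv), 2,6-lutidine, CH2Cl2, −78 to 0 °C
Reagents that add atoms: tert-butyldimethylsilyl trifluoromethanesulfonate, CC(C)(C)[Si](C)(C)OS(=O)(=O)C(F)(F)F
Why: Silyl triflate silylation protects both hydroxyls, and using TBS at all three positions makes any phenol-to-alkoxide silyl migration during step 12 inconsequential.

**Step 14**
Reactants: 18 tetrasilylated aryl bromide
Product: 20 3-{(1S,2S)-1,3-bis(TBSO)-1-[3-methoxy-4-(TIPSO)phenyl]propan-2-yl}-4-(TBSO)-5-methoxybenzaldehyde, via aryllithium 19 (not isolated)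
Conditions: n-BuLi, THF, −78 °C; DMF; aq NH4Cl
Reagents that add atoms: N,N-dimethylformamide, CN(C)C=O; n-butyllithium, [Li]CCCC (lithium in 19 only)
Why: Bromine–lithium exchange and DMF formylation install the benzylic carbon para to the silyloxy group.

**Step 15**
Reactants: 20 aldehyde
Product: 21 [3-{(1S,2S)-1,3-bis(TBSO)-1-[3-methoxy-4-(TIPSO)phenyl]propan-2-yl}-4-(TBSO)-5-methoxyphenyl]methanol
Conditions: NaBH4, THF/MeOH, 0 °C
Reagents that add atoms: none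
Why: Borohydride reduction of the aldehyde to the benzylic alcohol.

**Step 16**
Reactants: 21 benzylic alcohol
Product: 22 5-(bromomethyl)-1-{(1S,2S)-1,3-bis(TBSO)-1-[3-methoxy-4-(TIPSO)phenyl]propan-2-yl}-2-(TBSO)-3-methoxybenzene (fragment B)
Conditions: PPh3, CBr4, CH2Cl2, 0 °C
Reagents that add atoms: tetrabromomethane, BrC(Br)(Br)Br
Why: Appel bromination converts the primary benzylic alcohol to the bromide under neutral conditions that leave the silyl ethers intact.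

**Step 17**
Reactants: 14 imide; 6 3-methoxy-4-(TIPSO)benzaldehyde
Product: 25 (4S)-4-benzyl-3-{(2S,3S)-2-[5-bromo-2-(TBSO)-3-methoxyphenyl]-3-hydroxy-3-[3-methoxy-4-(TIPSO)phenyl]propanoyl}-1,3-oxazolidin-2-one, via boron enolate 23 (not isolated), via boron aldolate 24 (not isolated)
Conditions: Bu2BOTf, i-Pr2NEt, CH2Cl2, 0 °C; 6, −78 to 0 °C; pH 7 buffer, MeOH, H2O2
Reagents that add atoms: dibutylboron trifluoromethanesulfonate, CCCCB(CCCC)OS(=O)(=O)C(F)(F)F (atoms in 23 and 24 only)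
Why: Evans syn-aldol: the Z-dibutylboron enolate reacts through a Zimmerman–Traxler chair on the face away from the benzyl group, giving the (2S,3S) adduct, of which only C2 (the future C3 of the dihydrobenzofuran) must be controlled.

**Step 18**
Reactants: 25 syn-aldol adduct
Product: 26 (1S,2R)-2-[5-bromo-2-(TBSO)-3-methoxyphenyl]-1-[3-methoxy-4-(TIPSO)phenyl]propane-1,3-diol
Conditions: LiBH4, H2O (1 equiv), THF, 0 °C
Reagents that add atoms: none
Why: Reductive removal of the auxiliary to the primary alcohol, stereocentres untouched.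

**Step 19**
Reactants: 26 (1S,2R)-diol
Product: 27 (1S,2R)-2-(5-bromo-2-hydroxy-3-methoxyphenyl)-1-(4-hydroxy-3-methoxyphenyl)propane-1,3-diol
Conditions: Bu4NF, AcOH (1:1), THF, 0 °C to rt
Reagents that add atoms: none
Why: Fluoride desilylation cleaves both aryl silyl ethers and frees the two phenols needed for ring closure.

**Step 20**
Reactants: 27 tetraol
Product: 28 4-[(2S,3R)-5-bromo-3-(hydroxymethyl)-7-methoxy-2,3-dihydro-1-benzofuran-2-yl]-2-methoxyphenol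
Conditions: TsOH·H2O (10 mol%), MeCN (0.01 M), rt
Reagents that add atoms: none
Why: Acid ionises the para-hydroxybenzylic alcohol to a quinone methide that the neighbouring phenol traps in a 5-exo cyclisation (biomimetic phenylcoumaran formation); the existing C3 centre directs the aryl group trans, so C2 becomes S whatever the carbinol configuration was.

**Step 21**
Reactants: 28 dihydrobenzofuran diol
Product: 29 (2S,3R)-5-bromo-3-[(TBSO)methyl]-2-[4-(TBSO)-3-methoxyphenyl]-7-methoxy-2,3-dihydro-1-benzofuran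
Conditions: TBSCl (2.5 equiv), imidazole, DMF, rt
Reagents that add atoms: tert-butyl(chloro)dimethylsilane, CC(C)(C)[Si](C)(C)Cl
Why: Silyl ether formation on the phenol and the primary alcohol.

**Step 22**
Reactants: 30 malonic acid
Product: 31 bis(prop-2-en-1-yl) propanedioate (diallyl malonate)
Conditions: allyl alcohol (excess), TsOH (cat.), toluene, reflux, Dean–Stark
Reagents that add atoms: prop-2-en-1-ol, C=CCO
Why: Fischer esterification with azeotropic water removal gives an ester that can later be removed with zerovalent palladium under neutral conditions.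

**Step 23**
Reactants: 31 diallyl malonate; 32 (R)-epichlorohydrin
Product: 34 prop-2-en-1-yl (1S,5R)-2-oxo-3-oxabicyclo[3.1.0]hexane-1-carboxylate, via epoxy malonate 33 (not isolated)
Conditions: NaH (1.1 equiv) in allyl alcohol (gives NaOCH2CH=CH2), 0 °C; 32; then 80 °C
Reagents that add atoms: none
Why: Tandem malonate alkylation: epoxide opening at CH2, re-closure to a new epoxide with loss of chloride, 3-exo-tet cyclopropanation with inversion at the stereocentre and lactonisation give the cis-fused (1S,5R) lactone, transferring the chirality of (R)-epichlorohydrin.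

**Step 24**
Reactants: 29 dihydrobenzofuran bromide; 34 bicyclic lactone
Product: 37 prop-2-en-1-yl (3S,4R)-4-{[(2S,3R)-3-[(TBSO)methyl]-2-[4-(TBSO)-3-methoxyphenyl]-7-methoxy-2,3-dihydro-1-benzofuran-5-yl]methyl}-2-oxooxolane-3-carboxylate (trans epimer shown; C3 is epimerisable), via aryllithium 35 (not isolated), via arylmagnesium bromide 36 (not isolated)
Conditions: n-BuLi, THF, −78 °C; MgBr2·OEt2, −78 to −30 °C; CuI (20 mol%), 34 (1.5 equiv), −30 to 0 °C; aq NH4Cl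
Reagents that add atoms: n-butyllithium, [Li]CCCC (lithium in 35 only); magnesium bromide, Br[Mg]Br (atoms in 36 only)
Why: Copper-catalysed homoconjugate (SN2-type) opening of the doubly activated cyclopropane at its CH2 group by the aryl Grignard reagent; C5 of the bicycle is untouched and becomes the R-configured C4 of the lactone.

**Step 25**
Reactants: 37 allyl ester lactone
Product: 39 (4R)-4-{[(2S,3R)-3-[(TBSO)methyl]-2-[4-(TBSO)-3-methoxyphenyl]-7-methoxy-2,3-dihydro-1-benzofuran-5-yl]methyl}oxolan-2-one (fragment A), via carboxylic acid 38 (not isolated)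
Conditions: Pd(PPh3)4 (5 mol%), morpholine, THF, rt; then toluene, 110 °C
Reagents that add atoms: none
Why: Tsuji–Trost deallylation (zerovalent palladium, morpholine as allyl acceptor) gives the malonic half-acid, which decarboxylates on heating.

**Step 26**
Reactants: 39 fragment A lactone; 22 fragment B benzylic bromide
Product: 41 (3R,4R)-3-{[3-{(1S,2S)-1,3-bis(TBSO)-1-[3-methoxy-4-(TIPSO)phenyl]propan-2-yl}-4-(TBSO)-5-methoxyphenyl]methyl}-4-{[(2S,3R)-3-[(TBSO)methyl]-2-[4-(TBSO)-3-methoxyphenyl]-7-methoxy-2,3-dihydro-1-benzofuran-5-yl]methyl}oxolan-2-one, via lithium enolate 40 (not isolated)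
Conditions: LiN(SiMe3)2 (1.05 equiv), THF, −78 °C; then 22, DMPU, −78 to −40 °C
Reagents that add atoms: lithium bis(trimethylsilyl)amide, [Li]N([Si](C)(C)C)[Si](C)(C)C (lithium in 40 only)
Why: Lactone enolate alkylation in which the benzylic bromide approaches anti to the C4 substituent, giving the trans (3R,4R) dibenzylbutyrolactone.

**Step 27**
Reactants: 41 hexasilylated lactone
Product: 42 target, (3R,4R)-3-{[3-[(1S,2S)-1,3-dihydroxy-1-(4-hydroxy-3-methoxyphenyl)propan-2-yl]-4-hydroxy-5-methoxyphenyl]methyl}-4-{[(2S,3R)-2-(4-hydroxy-3-methoxyphenyl)-3-(hydroxymethyl)-7-methoxy-2,3-dihydro-1-benzofuran-5-yl]methyl}oxolan-2-one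
Conditions: Bu4NF (10 equiv), AcOH (10 equiv), THF, 0 to 40 °C
Reagents that add atoms: none
Why: Global fluoride desilylation, with AcOH buffering so the freed para-hydroxybenzylic alcohol does not form a quinone methide and close onto the neighbouring phenol, and so the lactone does not epimerise.

**Compound list**
1 | catechol | Oc1ccccc1O | starting material
2 | guaiacol (2-methoxyphenol) | COc1ccccc1O | intermediate
3 | 4-bromo-2-methoxyphenol | COc1cc(Br)ccc1O | intermediate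
4 | (4-bromo-2-methoxyphenoxy)triisopropylsilane | COc1cc(Br)ccc1O[Si](C(C)C)(C(C)C)C(C)C | intermediate
5 | [3-methoxy-4-(TIPSO)phenyl]lithium | [Li]c1ccc(O[Si](C(C)C)(C(C)C)C(C)C)c(OC)c1 | intermediate
6 | 3-methoxy-4-(TIPSO)benzaldehyde | COc1cc(C=O)ccc1O[Si](C(C)C)(C(C)C)C(C)C | intermediate
7 | allyl bromide | C=CCBr | starting material
8 | 1-(allyloxy)-4-bromo-2-methoxybenzene | C=CCOc1ccc(Br)cc1OC | intermediate
9 | 2-allyl-4-bromo-6-methoxyphenol | C=CCc1cc(Br)cc(OC)c1O | intermediate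
10 | (2-allyl-4-bromo-6-methoxyphenoxy)(tert-butyl)dimethylsilane | C=CCc1cc(Br)cc(OC)c1O[Si](C)(C)C(C)(C)C | intermediate
11 | 2-[5-bromo-2-(TBSO)-3-methoxyphenyl]acetaldehyde | O=CCc1cc(Br)cc(OC)c1O[Si](C)(C)C(C)(C)C | intermediate
12 | 2-[5-bromo-2-(TBSO)-3-methoxyphenyl]acetic acid | OC(=O)Cc1cc(Br)cc(OC)c1O[Si](C)(C)C(C)(C)C | intermediate
13 | [5-bromo-2-(TBSO)-3-methoxyphenyl]acetic pivalic anhydride | CC(C)(C)C(=O)OC(=O)Cc1cc(Br)cc(OC)c1O[Si](C)(C)C(C)(C)C | intermediate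
14 | (4S)-4-benzyl-3-{[5-bromo-2-(TBSO)-3-methoxyphenyl]acetyl}-1,3-oxazolidin-2-one | O=C(Cc1cc(Br)cc(OC)c1O[Si](C)(C)C(C)(C)C)N1[C@@H](Cc2ccccc2)COC1=O | intermediate
15 | trimethylsilyl ether of 16 (2R,3S) | COc1cc([C@@H](O[Si](C)(C)C)[C@H](C(=O)N2[C@@H](Cc3ccccc3)COC2=O)c2cc(Br)cc(OC)c2O[Si](C)(C)C(C)(C)C)ccc1O[Si](C(C)C)(C(C)C)C(C)C | intermediate
16 | (4S)-4-benzyl-3-{(2R,3S)-2-[5-bromo-2-(TBSO)-3-methoxyphenyl]-3-hydroxy-3-[3-methoxy-4-(TIPSO)phenyl]propanoyl}-1,3-oxazolidin-2-one | COc1cc([C@@H](O)[C@H](C(=O)N2[C@@H](Cc3ccccc3)COC2=O)c2cc(Br)cc(OC)c2O[Si](C)(C)C(C)(C)C)ccc1O[Si](C(C)C)(C(C)C)C(C)C | intermediate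
17 | (1S,2S)-2-[5-bromo-2-(TBSO)-3-methoxyphenyl]-1-[3-methoxy-4-(TIPSO)phenyl]propane-1,3-diol | COc1cc([C@@H](O)[C@H](CO)c2cc(Br)cc(OC)c2O[Si](C)(C)C(C)(C)C)ccc1O[Si](C(C)C)(C(C)C)C(C)C | intermediate
18 | 5-bromo-1-{(1S,2S)-1,3-bis(TBSO)-1-[3-methoxy-4-(TIPSO)phenyl]propan-2-yl}-2-(TBSO)-3-methoxybenzene | COc1cc([C@@H](O[Si](C)(C)C(C)(C)C)[C@H](CO[Si](C)(C)C(C)(C)C)c2cc(Br)cc(OC)c2O[Si](C)(C)C(C)(C)C)ccc1O[Si](C(C)C)(C(C)C)C(C)C | intermediate
19 | aryllithium from 18 (Li in place of Br) | COc1cc([C@@H](O[Si](C)(C)C(C)(C)C)[C@H](CO[Si](C)(C)C(C)(C)C)c2cc([Li])cc(OC)c2O[Si](C)(C)C(C)(C)C)ccc1O[Si](C(C)C)(C(C)C)C(C)C | intermediate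
20 | 3-{(1S,2S)-1,3-bis(TBSO)-1-[3-methoxy-4-(TIPSO)phenyl]propan-2-yl}-4-(TBSO)-5-methoxybenzaldehyde | COc1cc([C@@H](O[Si](C)(C)C(C)(C)C)[C@H](CO[Si](C)(C)C(C)(C)C)c2cc(C=O)cc(OC)c2O[Si](C)(C)C(C)(C)C)ccc1O[Si](C(C)C)(C(C)C)C(C)C | intermediate
21 | [3-{(1S,2S)-1,3-bis(TBSO)-1-[3-methoxy-4-(TIPSO)phenyl]propan-2-yl}-4-(TBSO)-5-methoxyphenyl]methanol | COc1cc([C@@H](O[Si](C)(C)C(C)(C)C)[C@H](CO[Si](C)(C)C(C)(C)C)c2cc(CO)cc(OC)c2O[Si](C)(C)C(C)(C)C)ccc1O[Si](C(C)C)(C(C)C)C(C)C | intermediate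
22 | 5-(bromomethyl)-1-{(1S,2S)-1,3-bis(TBSO)-1-[3-methoxy-4-(TIPSO)phenyl]propan-2-yl}-2-(TBSO)-3-methoxybenzene (fragment B) | COc1cc([C@@H](O[Si](C)(C)C(C)(C)C)[C@H](CO[Si](C)(C)C(C)(C)C)c2cc(CBr)cc(OC)c2O[Si](C)(C)C(C)(C)C)ccc1O[Si](C(C)C)(C(C)C)C(C)C | intermediate
23 | (Z)-dibutylboron enolate of 14 | CCCCB(CCCC)O/C(=C\c1cc(Br)cc(OC)c1O[Si](C)(C)C(C)(C)C)N1[C@@H](Cc2ccccc2)COC1=O | intermediate
24 | dibutylboron aldolate of 25 (2S,3S) | COc1cc([C@@H](OB(CCCC)CCCC)[C@@H](C(=O)N2[C@@H](Cc3ccccc3)COC2=O)c2cc(Br)cc(OC)c2O[Si](C)(C)C(C)(C)C)ccc1O[Si](C(C)C)(C(C)C)C(C)C | intermediate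
25 | (4S)-4-benzyl-3-{(2S,3S)-2-[5-bromo-2-(TBSO)-3-methoxyphenyl]-3-hydroxy-3-[3-methoxy-4-(TIPSO)phenyl]propanoyl}-1,3-oxazolidin-2-one | COc1cc([C@@H](O)[C@@H](C(=O)N2[C@@H](Cc3ccccc3)COC2=O)c2cc(Br)cc(OC)c2O[Si](C)(C)C(C)(C)C)ccc1O[Si](C(C)C)(C(C)C)C(C)C | intermediate
26 | (1S,2R)-2-[5-bromo-2-(TBSO)-3-methoxyphenyl]-1-[3-methoxy-4-(TIPSO)phenyl]propane-1,3-diol | COc1cc([C@@H](O)[C@@H](CO)c2cc(Br)cc(OC)c2O[Si](C)(C)C(C)(C)C)ccc1O[Si](C(C)C)(C(C)C)C(C)C | intermediate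
27 | (1S,2R)-2-(5-bromo-2-hydroxy-3-methoxyphenyl)-1-(4-hydroxy-3-methoxyphenyl)propane-1,3-diol | COc1cc([C@@H](O)[C@@H](CO)c2cc(Br)cc(OC)c2O)ccc1O | intermediate
28 | 4-[(2S,3R)-5-bromo-3-(hydroxymethyl)-7-methoxy-2,3-dihydro-1-benzofuran-2-yl]-2-methoxyphenol | Brc1cc(OC)c2c(c1)[C@H](CO)[C@@H](c1ccc(O)c(OC)c1)O2 | intermediate
29 | (2S,3R)-5-bromo-3-[(TBSO)methyl]-2-[4-(TBSO)-3-methoxyphenyl]-7-methoxy-2,3-dihydro-1-benzofuran | Brc1cc(OC)c2c(c1)[C@H](CO[Si](C)(C)C(C)(C)C)[C@@H](c1ccc(O[Si](C)(C)C(C)(C)C)c(OC)c1)O2 | intermediate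
30 | malonic acid | OC(=O)CC(O)=O | starting material
31 | bis(prop-2-en-1-yl) propanedioate | C=CCOC(=O)CC(=O)OCC=C | intermediate
32 | (R)-epichlorohydrin | ClC[C@H]1CO1 | starting material
33 | bis(prop-2-en-1-yl) 2-{[(2R)-oxiran-2-yl]methyl}propanedioate | C=CCOC(=O)C(C[C@@H]1CO1)C(=O)OCC=C | intermediate
34 | prop-2-en-1-yl (1S,5R)-2-oxo-3-oxabicyclo[3.1.0]hexane-1-carboxylate | O=C1OC[C@@H]2C[C@]12C(=O)OCC=C | intermediate
35 | aryllithium from 29 (Li at C5) | [Li]c1cc(OC)c2c(c1)[C@H](CO[Si](C)(C)C(C)(C)C)[C@@H](c1ccc(O[Si](C)(C)C(C)(C)C)c(OC)c1)O2 | intermediate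
36 | arylmagnesium bromide from 29 (MgBr at C5) | Br[Mg]c1cc(OC)c2c(c1)[C@H](CO[Si](C)(C)C(C)(C)C)[C@@H](c1ccc(O[Si](C)(C)C(C)(C)C)c(OC)c1)O2 | intermediate
37 | prop-2-en-1-yl (3S,4R)-4-{[(2S,3R)-3-[(TBSO)methyl]-2-[4-(TBSO)-3-methoxyphenyl]-7-methoxy-2,3-dihydro-1-benzofuran-5-yl]methyl}-2-oxooxolane-3-carboxylate (trans epimer; C3 epimerisable) | C=CCOC(=O)[C@H]1C(=O)OC[C@@H]1Cc1cc(OC)c2c(c1)[C@H](CO[Si](C)(C)C(C)(C)C)[C@@H](c1ccc(O[Si](C)(C)C(C)(C)C)c(OC)c1)O2 | intermediate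
38 | (3S,4R)-4-{[...-2,3-dihydro-1-benzofuran-5-yl]methyl}-2-oxooxolane-3-carboxylic acid (acid of 37) | OC(=O)[C@H]1C(=O)OC[C@@H]1Cc1cc(OC)c2c(c1)[C@H](CO[Si](C)(C)C(C)(C)C)[C@@H](c1ccc(O[Si](C)(C)C(C)(C)C)c(OC)c1)O2 | intermediate
39 | (4R)-4-{[(2S,3R)-3-[(TBSO)methyl]-2-[4-(TBSO)-3-methoxyphenyl]-7-methoxy-2,3-dihydro-1-benzofuran-5-yl]methyl}oxolan-2-one (fragment A) | O=C1OC[C@@H](C1)Cc1cc(OC)c2c(c1)[C@H](CO[Si](C)(C)C(C)(C)C)[C@@H](c1ccc(O[Si](C)(C)C(C)(C)C)c(OC)c1)O2 | intermediate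
40 | lithium enolate of 39 | [Li]OC1=C[C@H](CO1)Cc1cc(OC)c2c(c1)[C@H](CO[Si](C)(C)C(C)(C)C)[C@@H](c1ccc(O[Si](C)(C)C(C)(C)C)c(OC)c1)O2 | intermediate
41 | hexasilylated target (3R,4R; five TBS, one TIPS) | COc1cc([C@@H](O[Si](C)(C)C(C)(C)C)[C@H](CO[Si](C)(C)C(C)(C)C)c2cc(C[C@H]3C(=O)OC[C@@H]3Cc3cc(OC)c4c(c3)[C@H](CO[Si](C)(C)C(C)(C)C)[C@@H](c3ccc(O[Si](C)(C)C(C)(C)C)c(OC)c3)O4)cc(OC)c2O[Si](C)(C)C(C)(C)C)ccc1O[Si](C(C)C)(C(C)C)C(C)C | intermediate
42 | CNP0186558.2 | COc1cc([C@@H](O)[C@H](CO)c2cc(C[C@H]3C(=O)OC[C@@H]3Cc3cc(OC)c4c(c3)[C@H](CO)[C@@H](c3ccc(O)c(OC)c3)O4)cc(OC)c2O)ccc1O | target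

**Totals**
Total step count: 27.
Longest linear sequence: 17 steps (1, 2, 5–10, 17–21, 24–27).

**Steps most likely to fail, with fallbacks**

Step 11. The MgCl2-catalysed anti-aldol is the least precedented step, because the arylacetyl imide is ortho-disubstituted and the aldehyde is electron-rich; it may stall or give poor anti-selectivity. The fallback replaces it by a syn-aldol followed by inversion of the carbinol; it sets out from acid 12 and comes back at 18. Acid 12 is converted through mixed anhydride 13 and (R)-4-benzyl-1,3-oxazolidin-2-one into the enantiomeric imide F1. Bu2BOTf and i-Pr2NEt give its Z-boron enolate F2, which adds to 6 to give boron aldolate F3 and, after H2O2 work-up, the (2R,3R) syn-adduct F4. LiBH4 gives the (1R,2S)-diol F5. TBSCl and imidazole at 0 °C silylate only the primary hydroxyl, giving mono-silyl ether F6. A Mitsunobu reaction (PPh3, DIAD, 4-nitrobenzoic acid) inverts C1 to the (1S)-4-nitrobenzoate F7. i-Bu2AlH at −78 °C frees the (1S,2S)-alcohol F8, and TBSOTf with 2,6-lutidine converts F8 into 18.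

Step 24. The copper-catalysed cyclopropane opening uses a precious, functionalised aryl metal; carbonyl attack or sluggish transmetalation could ruin it. The fallback reverses the polarity and builds the lactone by auxiliary-controlled alkylation; it sets out from 29 and comes back at 39. Bromide 29 is lithiated to 35 and formylated with DMF to aldehyde F9. NaBH4 gives benzylic alcohol F10, and PPh3/CBr4 gives benzylic bromide F11. Separately, (R)-4-benzyl-1,3-oxazolidin-2-one is deprotonated with n-BuLi and acylated with pent-4-enoyl chloride to give pentenoyl imide F12. NaN(SiMe3)2 at −78 °C gives sodium enolate F13, which is alkylated by F11 anti to the auxiliary benzyl group (Evans alkylation) to give the (2S)-alkylated imide F14. LiBH4 gives the (2S)-pentenol F15, OsO4/NaIO4 cleaves the alkene to lactol F16, and TEMPO/PhI(OAc)2 oxidises F16 to 39.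

Step 26. The union of two large fragments by enolate alkylation may suffer from slow SN2 reaction, bis-alkylation or decomposition of the electron-rich benzylic bromide. The fallback is aldol addition followed by radical deoxygenation; it sets out from 39 and aldehyde 20 and comes back at 41. Lithium enolate 40 adds to 20 anti to the C4 substituent to give lithium aldolate F17 and, on work-up, hydroxy lactone F18 as a mixture of carbinol epimers. 1,1'-Thiocarbonyldiimidazole with DMAP gives imidazolylthiocarbonate F19, and Bu3SnH with AIBN in toluene at 90 °C (Barton–McCombie deoxygenation) gives 41.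

**Further compounds**
F1 | step 11 | (4R)-4-benzyl-3-{[5-bromo-2-(TBSO)-3-methoxyphenyl]acetyl}-1,3-oxazolidin-2-one | O=C(Cc1cc(Br)cc(OC)c1O[Si](C)(C)C(C)(C)C)N1[C@H](Cc2ccccc2)COC1=O
F2 | step 11 | (Z)-dibutylboron enolate of F1 | CCCCB(CCCC)O/C(=C\c1cc(Br)cc(OC)c1O[Si](C)(C)C(C)(C)C)N1[C@H](Cc2ccccc2)COC1=O
F3 | step 11 | dibutylboron aldolate of F4 (2R,3R) | COc1cc([C@H](OB(CCCC)CCCC)[C@H](C(=O)N2[C@H](Cc3ccccc3)COC2=O)c2cc(Br)cc(OC)c2O[Si](C)(C)C(C)(C)C)ccc1O[Si](C(C)C)(C(C)C)C(C)C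
F4 | step 11 | (4R)-4-benzyl-3-{(2R,3R)-2-[5-bromo-2-(TBSO)-3-methoxyphenyl]-3-hydroxy-3-[3-methoxy-4-(TIPSO)phenyl]propanoyl}-1,3-oxazolidin-2-one | COc1cc([C@H](O)[C@H](C(=O)N2[C@H](Cc3ccccc3)COC2=O)c2cc(Br)cc(OC)c2O[Si](C)(C)C(C)(C)C)ccc1O[Si](C(C)C)(C(C)C)C(C)C
F5 | step 11 | (1R,2S)-2-[5-bromo-2-(TBSO)-3-methoxyphenyl]-1-[3-methoxy-4-(TIPSO)phenyl]propane-1,3-diol | COc1cc([C@H](O)[C@H](CO)c2cc(Br)cc(OC)c2O[Si](C)(C)C(C)(C)C)ccc1O[Si](C(C)C)(C(C)C)C(C)C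
F6 | step 11 | (1R,2S)-2-[5-bromo-2-(TBSO)-3-methoxyphenyl]-3-(TBSO)-1-[3-methoxy-4-(TIPSO)phenyl]propan-1-ol | COc1cc([C@H](O)[C@H](CO[Si](C)(C)C(C)(C)C)c2cc(Br)cc(OC)c2O[Si](C)(C)C(C)(C)C)ccc1O[Si](C(C)C)(C(C)C)C(C)C
F7 | step 11 | (1S,2S)-2-[5-bromo-2-(TBSO)-3-methoxyphenyl]-3-(TBSO)-1-[3-methoxy-4-(TIPSO)phenyl]propyl 4-nitrobenzoate | COc1cc([C@@H](OC(=O)c2ccc(cc2)[N+](=O)[O-])[C@H](CO[Si](C)(C)C(C)(C)C)c2cc(Br)cc(OC)c2O[Si](C)(C)C(C)(C)C)ccc1O[Si](C(C)C)(C(C)C)C(C)C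
F8 | step 11 | (1S,2S)-2-[5-bromo-2-(TBSO)-3-methoxyphenyl]-3-(TBSO)-1-[3-methoxy-4-(TIPSO)phenyl]propan-1-ol | COc1cc([C@@H](O)[C@H](CO[Si](C)(C)C(C)(C)C)c2cc(Br)cc(OC)c2O[Si](C)(C)C(C)(C)C)ccc1O[Si](C(C)C)(C(C)C)C(C)C
F9 | step 24 | (2S,3R)-3-[(TBSO)methyl]-2-[4-(TBSO)-3-methoxyphenyl]-7-methoxy-2,3-dihydro-1-benzofuran-5-carbaldehyde | O=Cc1cc(OC)c2c(c1)[C@H](CO[Si](C)(C)C(C)(C)C)[C@@H](c1ccc(O[Si](C)(C)C(C)(C)C)c(OC)c1)O2
F10 | step 24 | {(2S,3R)-3-[(TBSO)methyl]-2-[4-(TBSO)-3-methoxyphenyl]-7-methoxy-2,3-dihydro-1-benzofuran-5-yl}methanol | OCc1cc(OC)c2c(c1)[C@H](CO[Si](C)(C)C(C)(C)C)[C@@H](c1ccc(O[Si](C)(C)C(C)(C)C)c(OC)c1)O2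
F11 | step 24 | (2S,3R)-5-(bromomethyl)-3-[(TBSO)methyl]-2-[4-(TBSO)-3-methoxyphenyl]-7-methoxy-2,3-dihydro-1-benzofuran | BrCc1cc(OC)c2c(c1)[C@H](CO[Si](C)(C)C(C)(C)C)[C@@H](c1ccc(O[Si](C)(C)C(C)(C)C)c(OC)c1)O2
F12 | step 24 | (4R)-4-benzyl-3-(pent-4-enoyl)-1,3-oxazolidin-2-one | C=CCCC(=O)N1[C@H](Cc2ccccc2)COC1=O
F13 | step 24 | (Z)-sodium enolate of F12 | [Na]O/C(=C\CC=C)N1[C@H](Cc2ccccc2)COC1=O
F14 | step 24 | (4R)-4-benzyl-3-[(2S)-2-{[(2S,3R)-3-[(TBSO)methyl]-2-[4-(TBSO)-3-methoxyphenyl]-7-methoxy-2,3-dihydro-1-benzofuran-5-yl]methyl}pent-4-enoyl]-1,3-oxazolidin-2-one | C=CC[C@@H](Cc1cc(OC)c2c(c1)[C@H](CO[Si](C)(C)C(C)(C)C)[C@@H](c1ccc(O[Si](C)(C)C(C)(C)C)c(OC)c1)O2)C(=O)N1[C@H](Cc2ccccc2)COC1=O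
F15 | step 24 | (2S)-2-{[(2S,3R)-3-[(TBSO)methyl]-2-[4-(TBSO)-3-methoxyphenyl]-7-methoxy-2,3-dihydro-1-benzofuran-5-yl]methyl}pent-4-en-1-ol | C=CC[C@@H](Cc1cc(OC)c2c(c1)[C@H](CO[Si](C)(C)C(C)(C)C)[C@@H](c1ccc(O[Si](C)(C)C(C)(C)C)c(OC)c1)O2)CO
F16 | step 24 | (4R)-4-{[(2S,3R)-3-[(TBSO)methyl]-2-[4-(TBSO)-3-methoxyphenyl]-7-methoxy-2,3-dihydro-1-benzofuran-5-yl]methyl}oxolan-2-ol (anomer mixture) | OC1C[C@@H](Cc2cc(OC)c3c(c2)[C@H](CO[Si](C)(C)C(C)(C)C)[C@@H](c2ccc(O[Si](C)(C)C(C)(C)C)c(OC)c2)O3)CO1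
F17 | step 26 | lithium aldolate of F18 | COc1cc([C@@H](O[Si](C)(C)C(C)(C)C)[C@H](CO[Si](C)(C)C(C)(C)C)c2cc(C(O[Li])[C@H]3C(=O)OC[C@@H]3Cc3cc(OC)c4c(c3)[C@H](CO[Si](C)(C)C(C)(C)C)[C@@H](c3ccc(O[Si](C)(C)C(C)(C)C)c(OC)c3)O4)cc(OC)c2O[Si](C)(C)C(C)(C)C)ccc1O[Si](C(C)C)(C(C)C)C(C)C
F18 | step 26 | (3S,4R)-3-[aryl(hydroxy)methyl] analogue of 41 (benzylic CH(OH) in place of CH2; carbinol epimers) | COc1cc([C@@H](O[Si](C)(C)C(C)(C)C)[C@H](CO[Si](C)(C)C(C)(C)C)c2cc(C(O)[C@H]3C(=O)OC[C@@H]3Cc3cc(OC)c4c(c3)[C@H](CO[Si](C)(C)C(C)(C)C)[C@@H](c3ccc(O[Si](C)(C)C(C)(C)C)c(OC)c3)O4)cc(OC)c2O[Si](C)(C)C(C)(C)C)ccc1O[Si](C(C)C)(C(C)C)C(C)C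
F19 | step 26 | O-(1H-imidazol-1-ylcarbonothioyl) derivative of F18 | COc1cc([C@@H](O[Si](C)(C)C(C)(C)C)[C@H](CO[Si](C)(C)C(C)(C)C)c2cc(C(OC(=S)n5ccnc5)[C@H]3C(=O)OC[C@@H]3Cc3cc(OC)c4c(c3)[C@H](CO[Si](C)(C)C(C)(C)C)[C@@H](c3ccc(O[Si](C)(C)C(C)(C)C)c(OC)c3)O4)cc(OC)c2O[Si](C)(C)C(C)(C)C)ccc1O[Si](C(C)C)(C(C)C)C(C)C
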